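The plan disconnects the C8–C9 bond of the ten-membered ring (germacrane numbering: C8 carries the methacrylate, C9 is the ring CH2 between C8 and alkene carbon C10). The homoallylic array O–C8–C9–C10=C1 is read as the retron of a carbonyl allylation. One operation, an intramolecular allylboration, closes the carbocycle, sets C8, fixes the ring-cis C1=C10 alkene and decides which CH2 on C10 becomes C9. Its precursor is an open chain: a C8 aldehyde, released in the flask from a silyl ether, tethered through C7–C2 to a C1-stereogenic allyl pinacol boronate made by sparteine-mediated lithiation–borylation. The α-methylene lactone is closed afterwards by oxidation of a 2-methylene-1,4-diol.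

Key step: step 18

Remark: atoms are numbered as in germacranolides (ring C1–C10; lactone carbons C11, C12 and exocyclic C13; C14 on C10; C15 on C4). Compounds 1, 4, 12, 16, 19, (−)-sparteine and all reagents are taken as commercial. Cb = N,N-diisopropylcarbamoyl.

Step 1
Reactants: 1 pentane-1,5-diol
Product: 2 5-hydroxypentyl N,N-diisopropylcarbamate
Conditions: iPr2NCOCl (1 equiv), 1 (3 equiv), Et3N, CH2Cl2, reflux
Reagents that add atoms: N,N-diisopropylcarbamoyl chloride, CC(C)N(C(C)C)C(=O)Cl
Why: O-carbamoylation of one hydroxyl, where the excess of the symmetric diol should keep the bis-carbamate low; the carbamate later directs the Hoppe lithiation at C1.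

Step 2
Reactants: 2 5-hydroxypentyl N,N-diisopropylcarbamate
Product: 3 5-[(N,N-diisopropylcarbamoyl)oxy]pentanoic acid
Conditions: TEMPO (cat.), PhI(OAc)2, MeCN/H2O, rt
Reagents that add atoms: water, O
Why: TEMPO/PhI(OAc)2 oxidation of the primary alcohol through the aldehyde hydrate to the acid should leave the carbamate untouched.

Step 3
Reactants: 3 5-[(N,N-diisopropylcarbamoyl)oxy]pentanoic acid; 4 (R)-4-benzyl-1,3-oxazolidin-2-one
Product: 6 (R)-N-acyl oxazolidinone of acid 3, via mixed pivalic anhydride 5 (not isolated)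
Conditions: t-BuCOCl, Et3N, THF, −20 °C; then LiCl, 4, rt
Reagents that add atoms: none
Why: N-acylation of the Evans auxiliary through the mixed anhydride with LiCl/Et3N activation is the standard attachment.

Step 4
Reactants: 6 (R)-N-acyl oxazolidinone of acid 3
Product: 7 α-allylated imide (C4 S)
Conditions: NaN(SiMe3)2, THF, −78 °C; allyl iodide, −78 → −45 °C
Reagents that add atoms: allyl iodide, C=CCI
Why: Evans asymmetric alkylation, in which the chelated Z sodium enolate should be allylated on the face away from the benzyl group of the (R) auxiliary, setting C4 as (S).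

Step 5
Reactants: 7 α-allylated imide (C4 S)
Product: 8 (S)-4-(hydroxymethyl)hept-6-en-1-yl N,N-diisopropylcarbamate
Conditions: LiBH4, MeOH (1 equiv), Et2O, 0 °C
Reagents that add atoms: none
Why: reductive removal of the auxiliary with LiBH4 should give the C15 alcohol without touching the hindered carbamate or epimerising C4.

Step 6
Reactants: 8 (S)-4-(hydroxymethyl)hept-6-en-1-yl N,N-diisopropylcarbamate
Product: 9 tert-butyldiphenylsilyl ether of 8
Conditions: t-BuPh2SiCl, imidazole, CH2Cl2, rt
Reagents that add atoms: tert-butylchlorodiphenylsilane, CC(C)(C)[Si](Cl)(c1ccccc1)c1ccccc1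
Why: silylation of the primary alcohol gives a group that should survive to the last step.

Step 7
Reactants: 9 tert-butyldiphenylsilyl ether of 8
Product: 11 C6 aldehyde (C4 S), via secondary ozonide 10 (not isolated)
Conditions: O3, CH2Cl2, −78 °C; PPh3, −78 °C → rt
Reagents that add atoms: ozone, [O-][O+]=O
Why: ozonolysis with reductive work-up cleaves the only alkene to the C6 aldehyde, the carbamate and silyl ether being inert to ozone.

Step 8
Reactants: 12 4-methyl hydrogen itaconate
Product: 13 methyl 3-(hydroxymethyl)but-3-enoate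
Conditions: BH3·SMe2, THF, −10 °C → rt; MeOH quench
Reagents that add atoms: none
Why: chemoselective borane reduction, since the free acid should be reduced through its acyloxyborane much faster than the methyl ester or the electron-poor alkene.

Step 9
Reactants: 13 methyl 3-(hydroxymethyl)but-3-enoate
Product: 14 methyl 3-[(tert-butyldimethylsilyloxy)methyl]but-3-enoate
Conditions: t-BuMe2SiCl, imidazole, CH2Cl2, 0 °C → rt
Reagents that add atoms: tert-butylchlorodimethylsilane, CC(C)(C)[Si](C)(C)Cl
Why: silylation blocks lactonisation of the γ-hydroxy ester and protects the future C12 oxygen.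

Step 10
Reactants: 14 methyl 3-[(tert-butyldimethylsilyloxy)methyl]but-3-enoate
Product: 15 3-[(tert-butyldimethylsilyloxy)methyl]but-3-enoic acid
Conditions: LiOH·H2O, THF/H2O, 0 °C; then 1 M HCl to pH 4
Reagents that add atoms: lithium hydroxide, [Li+].[OH-]
Why: saponification at low temperature, where the carboxylate formed should resist the deprotonation that would move the alkene into conjugation.

Step 11
Reactants: 15 3-[(tert-butyldimethylsilyloxy)methyl]but-3-enoic acid; 16 (S)-4-benzyl-1,3-oxazolidin-2-one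
Product: 18 (S)-N-acyl oxazolidinone of acid 15, via mixed pivalic anhydride 17 (not isolated)
Conditions: t-BuCOCl, Et3N, THF, −20 °C; then LiCl, 16, 0 °C
Reagents that add atoms: none
Why: N-acylation of the Evans auxiliary through the mixed anhydride, kept cold to avoid isomerising the β,γ-unsaturated acyl group.

Step 12
Reactants: 19 2-bromoprop-2-en-1-ol
Product: 20 (2-bromoallyloxy)(tert-butyl)diphenylsilane
Conditions: t-BuPh2SiCl, imidazole, CH2Cl2, rt
Reagents that add atoms: tert-butylchlorodiphenylsilane, CC(C)(C)[Si](Cl)(c1ccccc1)c1ccccc1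
Why: silylation protects the future C14 oxygen with the same group as C15.

Step 13
Reactants: 20 (2-bromoallyloxy)(tert-butyl)diphenylsilane
Product: 21 pinacol [3-(tert-butyldiphenylsilyloxy)prop-1-en-2-yl]boronate
Conditions: B2pin2, PdCl2(PPh3)2 (3 mol %), PPh3, KOPh, toluene, 50 °C
Reagents that add atoms: bis(pinacolato)diboron, CC1(C)OB(OC1(C)C)B1OC(C)(C)C(C)(C)O1
Why: Miyaura borylation of the alkenyl bromide (oxidative addition, phenoxide-assisted transmetalation, reductive elimination) should give the 1,1-disubstituted alkenyl boronate.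

Step 14
Reactants: 18 (S)-N-acyl oxazolidinone of acid 15; 11 C6 aldehyde (C4 S)
Product: 22 syn-aldol imide (4S 6R 7S)
Conditions: Bu2BOTf, iPr2NEt, CH2Cl2, −78 → 0 °C; 11, −78 → 0 °C; pH 7 buffer, MeOH, H2O2
Reagents that add atoms: none
Why: Evans syn-aldol through the Z boron enolate and a Zimmerman–Traxler chair, in which the (S) auxiliary should set C6 (R) and C7 (S) and α-attack of the dienolate keeps the 1,1-disubstituted alkene.

Step 15
Reactants: 22 syn-aldol imide (4S 6R 7S)
Product: 23 C6/C8 diol (4S 6R 7R)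
Conditions: LiBH4, MeOH, THF, 0 °C
Reagents that add atoms: none
Why: reductive cleavage of the imide with LiBH4 should give the C8 primary alcohol and release the auxiliary without retro-aldol.

Step 16
Reactants: 23 C6/C8 diol (4S 6R 7R)
Product: 24 bis(triethylsilyl) ether (4S 6R 7R)
Conditions: Et3SiOTf, 2,6-lutidine, CH2Cl2, −78 → 0 °C
Reagents that add atoms: triethylsilyl triflate, CC[Si](CC)(CC)OS(=O)(=O)C(F)(F)F
Why: silylation of both hydroxyls, the primary triethylsilyl ether at C8 serving as the latent aldehyde.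

Step 17
Reactants: 24 bis(triethylsilyl) ether (4S 6R 7R); 21 pinacol [3-(tert-butyldiphenylsilyloxy)prop-1-en-2-yl]boronate
Product: 27 allyl pinacol boronate (1R 4S 6R 7R), via lithiated carbamate 25 (not isolated), via boronate complex 26 (not isolated)
Conditions: s-BuLi, (−)-sparteine, Et2O, −78 °C, 5 h; 21, −78 °C; MgBr2·OEt2, −78 °C → reflux
Reagents that add atoms: none
Why: Hoppe-type sparteine-mediated α-lithiation removes the pro-S hydrogen at C1, the lithiated carbon adds to boron of 21 with retention, and the MgBr2-promoted Matteson-type 1,2-migration of the alkenyl group with inversion expels the carbamate, which should set C1 as (R) under reagent control.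

Step 18
Reactants: 27 allyl pinacol boronate (1R 4S 6R 7R)
Product: 30 ten-membered homoallylic alcohol (4S 6R 7R 8R), via aldehyde 28 (not isolated), via borate ester 29 (not isolated)
Conditions: (COCl)2, DMSO, CH2Cl2, −78 → −35 °C; iPr2NEt, −78 → 0 °C; then toluene (0.002 M), 23 → 45 °C; aq. NaHCO3
Reagents that add atoms: none
Why: Swern activation should convert the primary triethylsilyl ether directly into the C8 aldehyde 28 (the secondary and bulkier silyl ethers are untouched), and at high dilution the allyl boronate adds to it through a closed six-membered B–O=C8–C9=C10–C1 transition state with allylic transposition, so that C9 (the former =CH2) bonds to C8 and the alkene moves to C1=C10. The closest known reaction type is the intramolecular allylboration of ω-oxo α-substituted allyl boronates, which closes medium rings with a cis alkene inside the ring. The ten-membered carbocycle closes in the endo mode: the six-carbon tether C2–C7 bridges C1 and C8 of the chair, so both alkene carbons end up in the ring. C8 is set by chirality transfer from the (1R) boron-bearing carbon, because with C2 axial on C1 and C7 equatorial on C8 only one aldehyde face is reachable and it gives (8R); C4, C6 and C7 are spectators. The axial C2, enforced by the pinacol methyls and by A(1,2) strain with the C14 branch, should give the ring-cis C1=C10 geometry (C2 cis to C9). The step needs intra- over intermolecular addition (secured by dilution), attack through C9 (inherent to allylboration) and no epimerisation of the α-branched β,γ-unsaturated aldehyde (hindered amine, low temperature, no isolation).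

Step 19
Reactants: 30 ten-membered homoallylic alcohol (4S 6R 7R 8R)
Product: 31 C8 methacrylate (4S 6R 7R 8R)
Conditions: methacrylic anhydride, Et3N, DMAP (cat.), CH2Cl2, 0 °C → rt
Reagents that add atoms: methacrylic anhydride, CC(=C)C(=O)OC(=O)C(C)=C
Why: DMAP-catalysed acylation of the only free hydroxyl proceeds with retention at C8 and fixes O8 as the ester before O6 is released.

Step 20
Reactants: 31 C8 methacrylate (4S 6R 7R 8R)
Product: 32 C6/C12 diol (4S 6R 7S 8R)
Conditions: CSA (cat.), MeOH/CH2Cl2, 0 °C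
Reagents that add atoms: none
Why: acid-catalysed methanolysis should cleave the secondary triethylsilyl and the primary allylic tert-butyldimethylsilyl ethers far faster than the two primary tert-butyldiphenylsilyl ethers.

Step 21
Reactants: 32 C6/C12 diol (4S 6R 7S 8R)
Product: 35 bis-silylated α-methylene lactone (4S 6R 7S 8R), via hydroxy enal 33 (not isolated), via lactol 34 (not isolated)
Conditions: MnO2 (excess), CH2Cl2, rt
Reagents that add atoms: none
Why: MnO2 oxidative lactonisation of a 2-methylene-1,4-diol, in which only the allylic C12 alcohol is oxidised, the enal closes onto O6 as a lactol and is oxidised again; the C6–O bond is untouched, so the trans ring fusion from step 14 is kept and the esterified O8 cannot compete.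

Step 22
Reactants: 35 bis-silylated α-methylene lactone (4S 6R 7S 8R)
Product: 36 target CNP0546547.2
Conditions: HF·pyridine, pyridine, THF, 0 °C → rt
Reagents that add atoms: none
Why: buffered fluoride cleavage of both tert-butyldiphenylsilyl ethers should spare the methacrylate and the α-methylene lactone.

Compound list
1 | pentane-1,5-diol | OCCCCCO | starting material
2 | 5-hydroxypentyl N,N-diisopropylcarbamate | OCCCCCOC(=O)N(C(C)C)C(C)C | intermediate
3 | 5-[(N,N-diisopropylcarbamoyl)oxy]pentanoic acid | OC(=O)CCCCOC(=O)N(C(C)C)C(C)C | intermediate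
4 | (R)-4-benzyl-1,3-oxazolidin-2-one | O=C1OC[C@@H](Cc2ccccc2)N1 | starting material
5 | mixed anhydride of 3 with pivalic acid | CC(C)(C)C(=O)OC(=O)CCCCOC(=O)N(C(C)C)C(C)C | intermediate
6 | (R)-4-benzyl-3-{5-[(N,N-diisopropylcarbamoyl)oxy]pentanoyl}-1,3-oxazolidin-2-one | O=C1OC[C@@H](Cc2ccccc2)N1C(=O)CCCCOC(=O)N(C(C)C)C(C)C | intermediate
7 | (R)-4-benzyl-3-{(S)-2-allyl-5-[(N,N-diisopropylcarbamoyl)oxy]pentanoyl}-1,3-oxazolidin-2-one (C4 S) | O=C1OC[C@@H](Cc2ccccc2)N1C(=O)[C@H](CC=C)CCCOC(=O)N(C(C)C)C(C)C | intermediate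
8 | (S)-4-(hydroxymethyl)hept-6-en-1-yl N,N-diisopropylcarbamate | OC[C@H](CC=C)CCCOC(=O)N(C(C)C)C(C)C | intermediate
9 | (S)-4-[(tert-butyldiphenylsilyloxy)methyl]hept-6-en-1-yl N,N-diisopropylcarbamate | CC(C)(C)[Si](c1ccccc1)(c1ccccc1)OC[C@H](CC=C)CCCOC(=O)N(C(C)C)C(C)C | intermediate
10 | secondary ozonide (1,2,4-trioxolane) of 9 | CC(C)(C)[Si](c1ccccc1)(c1ccccc1)OC[C@H](CC1OCOO1)CCCOC(=O)N(C(C)C)C(C)C | intermediate
11 | (S)-4-[(tert-butyldiphenylsilyloxy)methyl]-6-oxohexyl N,N-diisopropylcarbamate (C6 aldehyde, C1 OCb, C15 silyl ether) | CC(C)(C)[Si](c1ccccc1)(c1ccccc1)OC[C@H](CC=O)CCCOC(=O)N(C(C)C)C(C)C | intermediate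
12 | 4-methyl hydrogen itaconate (4-methoxy-2-methylidene-4-oxobutanoic acid) | C=C(CC(=O)OC)C(=O)O | starting material
13 | methyl 3-(hydroxymethyl)but-3-enoate | C=C(CO)CC(=O)OC | intermediate
14 | methyl 3-[(tert-butyldimethylsilyloxy)methyl]but-3-enoate | C=C(CO[Si](C)(C)C(C)(C)C)CC(=O)OC | intermediate
15 | 3-[(tert-butyldimethylsilyloxy)methyl]but-3-enoic acid | C=C(CO[Si](C)(C)C(C)(C)C)CC(=O)O | intermediate
16 | (S)-4-benzyl-1,3-oxazolidin-2-one | O=C1OC[C@H](Cc2ccccc2)N1 | starting material
17 | mixed anhydride of 15 with pivalic acid | C=C(CO[Si](C)(C)C(C)(C)C)CC(=O)OC(=O)C(C)(C)C | intermediate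
18 | (S)-4-benzyl-3-{3-[(tert-butyldimethylsilyloxy)methyl]but-3-enoyl}-1,3-oxazolidin-2-one | O=C1OC[C@H](Cc2ccccc2)N1C(=O)CC(=C)CO[Si](C)(C)C(C)(C)C | intermediate
19 | 2-bromoprop-2-en-1-ol | OCC(Br)=C | starting material
20 | (2-bromoallyloxy)(tert-butyl)diphenylsilane | C=C(Br)CO[Si](c1ccccc1)(c1ccccc1)C(C)(C)C | intermediate
21 | 2-[3-(tert-butyldiphenylsilyloxy)prop-1-en-2-yl]-4,4,5,5-tetramethyl-1,3,2-dioxaborolane | C=C(CO[Si](c1ccccc1)(c1ccccc1)C(C)(C)C)B1OC(C)(C)C(C)(C)O1 | intermediate
22 | syn-aldol imide, open chain C1–C8: (S)-4-benzyl-oxazolidinone on the C8 carbonyl; C7 (S) carries the 3-(tert-butyldimethylsilyloxy)prop-1-en-2-yl group (C11=C13, C12); C6 (R) free OH; C4 (S) carries CH2OSiPh2tBu (C15); C1 carries OCb | O=C1OC[C@H](Cc2ccccc2)N1C(=O)[C@@H](C(=C)CO[Si](C)(C)C(C)(C)C)[C@H](O)C[C@H](CCCOC(=O)N(C(C)C)C(C)C)CO[Si](c3ccccc3)(c3ccccc3)C(C)(C)C | intermediate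
23 | diol from 22: C8 is CH2OH, C6 (R) OH, C7 (R), C4 (S), other groups as in 22 | OC[C@@H](C(=C)CO[Si](C)(C)C(C)(C)C)[C@H](O)C[C@H](CCCOC(=O)N(C(C)C)C(C)C)CO[Si](c1ccccc1)(c1ccccc1)C(C)(C)C | intermediate
24 | bis(triethylsilyl) ether of 23 (O6 and O8 silylated; 4S,6R,7R) | CC[Si](CC)(CC)OC[C@@H](C(=C)CO[Si](C)(C)C(C)(C)C)[C@H](O[Si](CC)(CC)CC)C[C@H](CCCOC(=O)N(C(C)C)C(C)C)CO[Si](c1ccccc1)(c1ccccc1)C(C)(C)C | intermediate
25 | (1S)-α-lithiated carbamate of 24 (sparteine ligand not drawn) | CC[Si](CC)(CC)OC[C@@H](C(=C)CO[Si](C)(C)C(C)(C)C)[C@H](O[Si](CC)(CC)CC)C[C@H](CC[C@H]([Li])OC(=O)N(C(C)C)C(C)C)CO[Si](c1ccccc1)(c1ccccc1)C(C)(C)C | intermediate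
26 | lithium boronate complex: C1 (S) bonded to OCb and to the tetracoordinate boron that carries pinacol and the alkenyl group of 21 | CC[Si](CC)(CC)OC[C@@H](C(=C)CO[Si](C)(C)C(C)(C)C)[C@H](O[Si](CC)(CC)CC)C[C@H](CC[C@@H](OC(=O)N(C(C)C)C(C)C)[B-]1(C(=C)CO[Si](c2ccccc2)(c2ccccc2)C(C)(C)C)OC(C)(C)C(C)(C)O1)CO[Si](c3ccccc3)(c3ccccc3)C(C)(C)C.[Li+] | intermediate
27 | allyl pinacol boronate: C1 (R) carries Bpin and the C10(=C9H2)C14H2OSiPh2tBu unit; C8 CH2OSiEt3; C6 (R) OSiEt3; C7 (R); C4 (S) | CC[Si](CC)(CC)OC[C@@H](C(=C)CO[Si](C)(C)C(C)(C)C)[C@H](O[Si](CC)(CC)CC)C[C@H](CC[C@@H](B1OC(C)(C)C(C)(C)O1)C(=C)CO[Si](c2ccccc2)(c2ccccc2)C(C)(C)C)CO[Si](c3ccccc3)(c3ccccc3)C(C)(C)C | intermediate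
28 | C8 aldehyde of 27 (1R,4S,6R,7S) | O=C[C@@H](C(=C)CO[Si](C)(C)C(C)(C)C)[C@H](O[Si](CC)(CC)CC)C[C@H](CC[C@@H](B1OC(C)(C)C(C)(C)O1)C(=C)CO[Si](c2ccccc2)(c2ccccc2)C(C)(C)C)CO[Si](c3ccccc3)(c3ccccc3)C(C)(C)C | intermediate
29 | pinacol borate ester of 30 (O8–Bpin) | CC1(C)OB(OC1(C)C)O[C@@H]2C/C(CO[Si](c3ccccc3)(c3ccccc3)C(C)(C)C)=C\CC[C@H](CO[Si](c4ccccc4)(c4ccccc4)C(C)(C)C)C[C@@H](O[Si](CC)(CC)CC)[C@@H]2C(=C)CO[Si](C)(C)C(C)(C)C | intermediate
30 | cyclodec-1(10)-ene (ring-cis alkene, E by CIP): C8 (R) OH; C7 (R) carries the 3-(tert-butyldimethylsilyloxy)prop-1-en-2-yl group; C6 (R) OSiEt3; C4 (S) CH2OSiPh2tBu; C10 CH2OSiPh2tBu | O[C@@H]1C/C(CO[Si](c2ccccc2)(c2ccccc2)C(C)(C)C)=C\CC[C@H](CO[Si](c3ccccc3)(c3ccccc3)C(C)(C)C)C[C@@H](O[Si](CC)(CC)CC)[C@@H]1C(=C)CO[Si](C)(C)C(C)(C)C | intermediate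
31 | C8 methacrylate of 30 (4S,6R,7R,8R) | C=C(C)C(=O)O[C@@H]1C/C(CO[Si](c2ccccc2)(c2ccccc2)C(C)(C)C)=C\CC[C@H](CO[Si](c3ccccc3)(c3ccccc3)C(C)(C)C)C[C@@H](O[Si](CC)(CC)CC)[C@@H]1C(=C)CO[Si](C)(C)C(C)(C)C | intermediate
32 | diol from 31: free C6 OH and free C12 allylic OH; both tert-butyldiphenylsilyl ethers kept (4S,6R,7S,8R) | C=C(C)C(=O)O[C@@H]1C/C(CO[Si](c2ccccc2)(c2ccccc2)C(C)(C)C)=C\CC[C@H](CO[Si](c3ccccc3)(c3ccccc3)C(C)(C)C)C[C@@H](O)[C@@H]1C(=C)CO | intermediate
33 | hydroxy enal from 32 (C12 aldehyde) | C=C(C)C(=O)O[C@@H]1C/C(CO[Si](c2ccccc2)(c2ccccc2)C(C)(C)C)=C\CC[C@H](CO[Si](c3ccccc3)(c3ccccc3)C(C)(C)C)C[C@@H](O)[C@@H]1C(=C)C=O | intermediate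
34 | lactol from 33 (O6–C12 hemiacetal, C12 epimers) | C=C(C)C(=O)O[C@@H]1C/C(CO[Si](c2ccccc2)(c2ccccc2)C(C)(C)C)=C\CC[C@H](CO[Si](c3ccccc3)(c3ccccc3)C(C)(C)C)C[C@H]2OC(O)C(=C)[C@H]12 | intermediate
35 | 14,15-bis(tert-butyldiphenylsilyl) ether of the target (4S,6R,7S,8R) | C=C(C)C(=O)O[C@@H]1C/C(CO[Si](c2ccccc2)(c2ccccc2)C(C)(C)C)=C\CC[C@H](CO[Si](c3ccccc3)(c3ccccc3)C(C)(C)C)C[C@H]2OC(=O)C(=C)[C@H]12 | intermediate
36 | CNP0546547.2 (4S,6R,7S,8R; ring-cis C1=C10) | C=C(C)C(=O)O[C@@H]1C/C(CO)=C\CC[C@H](CO)C[C@H]2OC(=O)C(=C)[C@H]12 | target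

Total step count: 22. Longest linear sequence: 16 steps (steps 1–7, then 14–22).

Steps most likely to fail

Step 18. The ring closure may lose to intermolecular allylboration, the α-branched β,γ-unsaturated aldehyde may epimerise or move into conjugation, and the aldehyde may be attacked on its other face through a boat-shaped bicyclic arrangement. The last process would turn 27 into the C8 epimer of 30, the 8-epi alcohol F1, in the same operation. F1 would then be esterified with methacrylic acid under Mitsunobu conditions (PPh3, DIAD, toluene, 0 °C → rt). This inverts C8 and gives methacrylate 31, where the route resumes at step 20. The fallback sets out from 27 and comes back at 31.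

Step 17. Capture of the hindered 2-substituted alkenyl boronate by the sparteine-bound carbenoid may be slow, so that the lithiated carbamate decomposes before the boronate complex forms or rearranges. In the fallback the two events are separated. The lithiated carbamate from 24 is trapped with 2-isopropoxy-4,4,5,5-tetramethyl-1,3,2-dioxaborolane to give the isolable α-carbamoyloxy boronate F2. Bromide 20 is converted separately into its alkenyllithium (t-BuLi, Et2O, −78 °C) and added to F2 at −78 °C. MgBr2·OEt2 and warming then trigger the same 1,2-migration with loss of the carbamate to give 27. The fallback sets out from 24 and comes back at 27.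

Step 21. The double oxidation on MnO2 may stall at the lactol, and the methacrylate may migrate to the free C6 hydroxyl during a long contact time. In the fallback 32 is oxidised with TEMPO (cat.)/PhI(OAc)2 only as far as lactol 34, which is isolated. Pinnick oxidation (NaClO2, NaH2PO4, 2-methyl-2-butene, t-BuOH/H2O) of its open form 33 gives the hydroxy acid F3. F3 lactonises on mild acid treatment (PPTS, CH2Cl2) to 35. The fallback sets out from 32 and comes back at 35.

Further compounds
F1 | step 18 | 8-epi alcohol, C8 (S) epimer of 30 | O[C@H]1C/C(CO[Si](c2ccccc2)(c2ccccc2)C(C)(C)C)=C\CC[C@H](CO[Si](c3ccccc3)(c3ccccc3)C(C)(C)C)C[C@@H](O[Si](CC)(CC)CC)[C@@H]1C(=C)CO[Si](C)(C)C(C)(C)C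
F2 | step 17 | α-carbamoyloxy pinacol boronate of 24, C1 (S) | CC[Si](CC)(CC)OC[C@@H](C(=C)CO[Si](C)(C)C(C)(C)C)[C@H](O[Si](CC)(CC)CC)C[C@H](CC[C@@H](OC(=O)N(C(C)C)C(C)C)B1OC(C)(C)C(C)(C)O1)CO[Si](c1ccccc1)(c1ccccc1)C(C)(C)C
F3 | step 21 | hydroxy acid from 33 (C12 carboxylic acid, free C6 OH) | C=C(C)C(=O)O[C@@H]1C/C(CO[Si](c2ccccc2)(c2ccccc2)C(C)(C)C)=C\CC[C@H](CO[Si](c3ccccc3)(c3ccccc3)C(C)(C)C)C[C@@H](O)[C@@H]1C(=C)C(=O)O
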